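## Retrosynthetic overview

1. The C4(tetralin)–C1'(naphthalene) bond is cut last. The partners are the aryl(dimethyl)alane 11 of the silyl-protected bromonaphthol and the (1S,4R)-1,4-epoxytetralin 5, whose oxygen bridge is a temporary ring: it is the future C1–OH, the leaving group at C4 and the tether that delivers the aryl group cis.
2. Enabling feature: the methoxy group on C5 of the tetralin benzene ring is ortho to C4a, so only the C4–O bond of the bridge ionises (o-methoxybenzylic cation; C1 is attached meta). C1–OH and C4–aryl are cis-1,4, the footprint of a 1,4-oxygen bridge. On the other half, C4 of the 1-naphthol is para to the oxygen, where Br and then Al are placed.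
3. 5 comes from 5-methoxy-1-tetralone: benzylic bromination at C4, CBS reduction (sets C1), intramolecular Williamson closure of the bridge (C4 converges).
4. The naphthalene half comes from naphthalene-1,8-diol: mono-methylation, para-bromination, silylation. Both carbon bicycles are bought; the only ring made (step 3) is the oxygen bridge, opened again in step 7.
5. Desilylation ends the route.

Key step: step 7

Remark on the chemistry: the SMILES is read as the cis-(1S,4S) isomer (C1–OH and C4–aryl on the same face). Tetralin numbering used throughout: C1 = carbinol carbon, C4 = aryl-bearing carbon, C5 = methoxy carbon.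

## Route

Step 1
Reactants: 1 5-methoxy-3,4-dihydronaphthalen-1(2H)-one
Product: 2 rac-4-bromo-5-methoxy-3,4-dihydronaphthalen-1(2H)-one
Conditions: NBS (1.05 equiv), AIBN (5 mol %), PhCF3, 80 °C; used without chromatography
Reagents that add atoms: N-bromosuccinimide, O=C1CCC(=O)N1Br
Why: Wohl–Ziegler bromination; C4 is the only benzylic CH2, its radical is stabilised by the ring and the neighbouring methoxy group, and the acyl-deactivated ring should resist nuclear bromination.

Step 2
Reactants: 2 rac-4-bromo-5-methoxy-3,4-dihydronaphthalen-1(2H)-one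
Product: 3 (1S,4RS)-4-bromo-5-methoxy-1,2,3,4-tetrahydronaphthalen-1-ol
Conditions: (R)-2-methyl-CBS-oxazaborolidine (10 mol %), BH3·SMe2 (0.7 equiv), THF, −20 °C; MeOH, −20 °C; pH 7 buffer; crude into step 3
Reagents that add atoms: none
Why: Corey–Bakshi–Shibata reduction; the (R)-catalyst differentiates aryl (large) from CH2 (small) and should give the (S)-carbinol in both C4 epimers, the remote bromide having no influence.

Step 3
Reactants: 3 (1S,4RS)-4-bromo-5-methoxy-1,2,3,4-tetrahydronaphthalen-1-ol
Product: 5 (1S,4R)-5-methoxy-1,2,3,4-tetrahydro-1,4-epoxynaphthalene, via sodium alkoxide 4 (not isolated)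
Conditions: NaH (1.2 equiv), n-Bu4NBr (0.2 equiv), THF, 0 °C → rt
Reagents that add atoms: sodium hydride, [Na+].[H-] (its sodium is present only in 4, not in 5)
Why: intramolecular Williamson etherification through a boat, as trans-4-halocyclohexanols close to 7-oxabicyclo[2.2.1]heptanes; the trans (1S,4S) epimer closes with inversion at C4, the cis epimer is fed into it by SN2 bromide exchange at the activated benzylic carbon, and the bridge fixes C4 as R.

Step 4
Reactants: 6 naphthalene-1,8-diol
Product: 7 8-methoxynaphthalen-1-ol
Conditions: MeI (1.05 equiv), K2CO3 (1.0 equiv), acetone, rt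
Reagents that add atoms: iodomethane, CI
Why: Williamson O-methylation; the remaining OH is hydrogen-bonded to the new peri methoxy group and much less acidic, so the reaction should stop at the mono ether.

Step 5
Reactants: 7 8-methoxynaphthalen-1-ol
Product: 8 4-bromo-8-methoxynaphthalen-1-ol
Conditions: NBS (1.0 equiv), MeCN, −30 → 0 °C, dark
Reagents that add atoms: N-bromosuccinimide, O=C1CCC(=O)N1Br
Why: electrophilic aromatic bromination; the free hydroxyl is the stronger donor, so the phenolic ring reacts, and its para position C4 should be preferred over ortho C2 under polar aprotic, low-temperature conditions.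

Step 6
Reactants: 8 4-bromo-8-methoxynaphthalen-1-ol
Product: 9 [(4-bromo-8-methoxynaphthalen-1-yl)oxy](tert-butyl)dimethylsilane
Conditions: TBSCl (1.3 equiv), imidazole (2.5 equiv), DMF, rt → 40 °C
Reagents that add atoms: tert-butyldimethylsilyl chloride, CC(C)(C)[Si](C)(C)Cl
Why: O-silylation of the naphthol; the TBS ether masks the acidic OH for the organometallic step and is later removed by fluoride without touching the methyl ethers.

Step 7
Reactants: 9 [(4-bromo-8-methoxynaphthalen-1-yl)oxy](tert-butyl)dimethylsilane; 5 (1S,4R)-5-methoxy-1,2,3,4-tetrahydro-1,4-epoxynaphthalene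
Product: 13 (1S,4S)-4-[4-(tert-butyldimethylsilyloxy)-5-methoxynaphthalen-1-yl]-5-methoxy-1,2,3,4-tetrahydronaphthalen-1-ol, via aryllithium 10 (not isolated), via aryldimethylalane 11 (not isolated), via dimethylaluminium alkoxide 12 (not isolated)
Conditions: 9 (1.5 equiv), n-BuLi (1.5 equiv), Et2O, −78 → −20 °C; Me2AlCl (1.5 equiv, hexanes), −78 → 0 °C; solvent switch to PhMe; 5 (1.0 equiv), −20 °C → rt; aq. Rochelle salt
Reagents that add atoms: n-butyllithium, CCCC[Li] (Li of 10); dimethylaluminium chloride, C[Al](C)Cl (AlMe2 of 11 and 12); none of these atoms remains in 13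
Why: Proposed new method: the alane binds the bridging oxygen, the C4–O bond ionises to an o-methoxybenzylic cation while the aluminate stays on the C1 oxygen on the upper face, and the naphthyl group migrates from aluminium to C4 through its ipso carbon (naphthalene C1) within this zwitterion; the closest known reaction types are the retentive ring-opening C-arylation of 1,6-anhydro sugars and the syn opening of glycal and benzylic epoxides by aryl- and alkylalanes, here carried over from acetal and epoxide carbons to a strained benzylic ether. No ring is closed; the temporary 7-oxabicyclo[2.2.1] bridge from step 3 is opened and leaves its oxygen as the C1 alkoxide. The C1 stereocentre (S, from step 2) is untouched because its C–O bond is never broken, and the new C4 stereocentre is controlled by the tether: delivery from O–Al across the boat places the naphthyl group where the bridge oxygen was (retention; the descriptor changes from R to S only through the priority rules), which gives the cis-1,4 relation. The step needs (i) cleavage of C4–O and not C1–O, secured by the methoxy group on C5, which is ortho to C4a and stabilises only the C4 cation, (ii) syn and not anti attack, secured by the intramolecular delivery and helped by a non-coordinating solvent, and (iii) aryl and not methyl transfer, in line with the known preference of mixed aryl(alkyl)alanes to transfer the sp2 group.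

Step 8
Reactants: 13 (1S,4S)-4-[4-(tert-butyldimethylsilyloxy)-5-methoxynaphthalen-1-yl]-5-methoxy-1,2,3,4-tetrahydronaphthalen-1-ol
Product: 14 target
Conditions: TBAF (1.1 equiv), AcOH (1.1 equiv), THF, 0 °C, argon
Reagents that add atoms: none
Why: fluoride-driven cleavage of the aryl silyl ether (strong Si–F bond); the buffered conditions should keep the electron-rich naphthol from oxidising and leave the benzylic alcohol, the methyl ethers and both stereocentres untouched.

## Compound list

1 | 5-methoxy-3,4-dihydronaphthalen-1(2H)-one | COc1cccc2c1CCCC2=O | starting material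
2 | rac-4-bromo-5-methoxy-3,4-dihydronaphthalen-1(2H)-one | COc1cccc2c1C(Br)CCC2=O | intermediate
3 | (1S,4RS)-4-bromo-5-methoxy-1,2,3,4-tetrahydronaphthalen-1-ol | COc1cccc2c1C(Br)CC[C@@H]2O | intermediate
4 | sodium (1S,4RS)-4-bromo-5-methoxy-1,2,3,4-tetrahydronaphthalen-1-olate | COc1cccc2c1C(Br)CC[C@@H]2[O-].[Na+] | intermediate (not isolated)
5 | (1S,4R)-5-methoxy-1,2,3,4-tetrahydro-1,4-epoxynaphthalene | COc1cccc2c1[C@H]1CC[C@@H]2O1 | intermediate
6 | naphthalene-1,8-diol | Oc1cccc2cccc(O)c12 | starting material
7 | 8-methoxynaphthalen-1-ol | COc1cccc2cccc(O)c12 | intermediate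
8 | 4-bromo-8-methoxynaphthalen-1-ol | COc1cccc2c(Br)ccc(O)c12 | intermediate
9 | [(4-bromo-8-methoxynaphthalen-1-yl)oxy](tert-butyl)dimethylsilane | COc1cccc2c(Br)ccc(O[Si](C)(C)C(C)(C)C)c12 | intermediate
10 | [4-(tert-butyldimethylsilyloxy)-5-methoxynaphthalen-1-yl]lithium | COc1cccc2c([Li])ccc(O[Si](C)(C)C(C)(C)C)c12 | intermediate (not isolated)
11 | [4-(tert-butyldimethylsilyloxy)-5-methoxynaphthalen-1-yl]dimethylalane | COc1cccc2c([Al](C)C)ccc(O[Si](C)(C)C(C)(C)C)c12 | intermediate (not isolated)
12 | dimethylaluminium (1S,4S)-4-[4-(tert-butyldimethylsilyloxy)-5-methoxynaphthalen-1-yl]-5-methoxy-1,2,3,4-tetrahydronaphthalen-1-olate | COc1cccc2c1[C@H](c1ccc(O[Si](C)(C)C(C)(C)C)c3c(OC)cccc13)CC[C@@H]2O[Al](C)C | intermediate (not isolated)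
13 | (1S,4S)-4-[4-(tert-butyldimethylsilyloxy)-5-methoxynaphthalen-1-yl]-5-methoxy-1,2,3,4-tetrahydronaphthalen-1-ol | COc1cccc2c1[C@H](c1ccc(O[Si](C)(C)C(C)(C)C)c3c(OC)cccc13)CC[C@@H]2O | intermediate
14 | (1S,4S)-4-(4-hydroxy-5-methoxynaphthalen-1-yl)-5-methoxy-1,2,3,4-tetrahydronaphthalen-1-ol | COc1cccc2c1[C@H](c1ccc(O)c3c(OC)cccc13)CC[C@@H]2O | target

## Step count and risks

Total steps: 8. Longest linear sequence: 5 (steps 1, 2, 3, 7, 8; the naphthalene branch, steps 4, 5, 6, 7, 8, is equally long).

Steps most likely to fail:

1. Step 7 (proposed new method). The zwitterion may collapse by proton loss from C3 (elimination), by methyl instead of aryl transfer, or by attack of a second alane from the lower face (loss of the cis relation); the bridge may also fail to ionise. The fallback uses known chemistry, an enantioconvergent nickel-catalysed Negishi arylation of a racemic secondary benzylic bromide followed by a catalyst-controlled CBS reduction. It sets out from racemic bromo ketone 2 and aryllithium 10 (made from 9 as in step 7) and comes back at 13. Transmetalation of 10 with ZnBr2 should give [4-(tert-butyldimethylsilyloxy)-5-methoxynaphthalen-1-yl]zinc bromide F1. Coupling of F1 with 2 under NiBr2·glyme and a chiral bis(oxazoline) (THF/CH2Cl2, −45 °C) passes both enantiomers of 2 through one benzylic radical and should converge on (S)-4-[4-(tert-butyldimethylsilyloxy)-5-methoxynaphthalen-1-yl]-5-methoxy-3,4-dihydronaphthalen-1(2H)-one F2; the ligand enantiomer that leads to S is to be chosen. Reduction of F2 with (R)-Me-CBS/BH3·SMe2, matched with the substrate's own preference for hydride attack anti to the pseudoaxial aryl group, should give 13, and step 8 follows unchanged.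

2. Step 3. Loss of HBr (E2 by the alkoxide or E1 from the methoxy-stabilised cation) may outrun the boat-shaped SN2 closure, and the cis epimer may equilibrate too slowly. The fallback turns the elimination into the route; it sets out from 3 and comes back at 5. DBU in toluene at 60 °C should convert both epimers into (S)-5-methoxy-1,2-dihydronaphthalen-1-ol F3. Iodoetherification (I2, NaHCO3, MeCN, 0 °C), in which the C1–OH attacks the iodonium ion at the methoxy-stabilised benzylic C4 in an anti addition, should give (1S,3S,4S)-3-iodo-5-methoxy-1,2,3,4-tetrahydro-1,4-epoxynaphthalene F4. Radical deiodination (Bu3SnH, AIBN, benzene, 80 °C) then gives 5.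

3. Step 1. Over-bromination, ionic α-bromination through the enol, and loss of HBr with aromatisation of the keto ring may erode the bromo ketone. The fallback removes the ketone before the bromination; it sets out from 1 and comes back at 3. (R)-Me-CBS reduction of 1 should give (S)-5-methoxy-1,2,3,4-tetrahydronaphthalen-1-ol F5, and acetylation (Ac2O, pyridine, DMAP) gives (S)-5-methoxy-1,2,3,4-tetrahydronaphthalen-1-yl acetate F6. Wohl–Ziegler bromination of F6 (NBS, AIBN, PhCF3) should occur at the C4 methylene, the acetoxy-bearing C1–H being deactivated, to give (1S,4RS)-4-bromo-5-methoxy-1,2,3,4-tetrahydronaphthalen-1-yl acetate F7. Reductive removal of the acetate (DIBAL-H, CH2Cl2, −78 °C) gives 3.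

Further compounds
F1 | step 7 | [4-(tert-butyldimethylsilyloxy)-5-methoxynaphthalen-1-yl]zinc bromide | COc1cccc2c([Zn]Br)ccc(O[Si](C)(C)C(C)(C)C)c12
F2 | step 7 | (S)-4-[4-(tert-butyldimethylsilyloxy)-5-methoxynaphthalen-1-yl]-5-methoxy-3,4-dihydronaphthalen-1(2H)-one | COc1cccc2c1[C@H](c1ccc(O[Si](C)(C)C(C)(C)C)c3c(OC)cccc13)CCC2=O
F3 | step 3 | (S)-5-methoxy-1,2-dihydronaphthalen-1-ol | COc1cccc2c1C=CC[C@@H]2O
F4 | step 3 | (1S,3S,4S)-3-iodo-5-methoxy-1,2,3,4-tetrahydro-1,4-epoxynaphthalene | COc1cccc2c1[C@H]1[C@@H](I)C[C@@H]2O1
F5 | step 1 | (S)-5-methoxy-1,2,3,4-tetrahydronaphthalen-1-ol | COc1cccc2c1CCC[C@@H]2O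
F6 | step 1 | (S)-5-methoxy-1,2,3,4-tetrahydronaphthalen-1-yl acetate | COc1cccc2c1CCC[C@@H]2OC(C)=O
F7 | step 1 | (1S,4RS)-4-bromo-5-methoxy-1,2,3,4-tetrahydronaphthalen-1-yl acetate | COc1cccc2c1C(Br)CC[C@@H]2OC(C)=O
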